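No rate constant is given, so the first step is to read apparent ones from what is known.

| setting | south-east | south | Saturday's | Friday's | Wednesday's | Tuesday's |
|---|---|---|---|---|---|---|
| Z | 0.050 M | 0.050 M | 0.050 M | 0.15 M | 0.050 M | 0.050 M |
| X | 0.052 M | 0.24 M | 0.120 M | 0.150 M | 0.0400 M | 0.150 M |
| L | 0.060 M | 0.060 M | 0.0600 M | 0.0600 M | 0.0600 M | 0.120 M |
| remark | run made earlier | run made earlier |  |  |  |  |
| time |  |  | 8.0 d | 8.0 d | 8.0 d | 8.0 d |

| run | time / d | J / % |
|---|---|---|
| south-east | 0.417 | 1.5 |
| south-east | 0.625 | 2.2 |
| south-east | 1.04 | 2.7 |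
| south-east | 1.67 | 8.4 |
| south-east | 2.50 | 13.5 |
| south-east | 4.00 | 22.8 |
| south-east | 6.00 | 32.2 |
| south | 0.333 | 1.7 |
| south | 0.833 | 8.6 |
| south | 1.67 | 18.8 |
| south | 2.50 | 27.7 |
| south | 3.00 | 30.5 |
| south | 4.00 | 37.5 |
| south | 6.00 | 50.2 |

(standard deviation of a reading: 1 percentage point)



1. all flasks from highest to lowest amount of J, in percent of the Z charged, at 8.0 d (Saturday's / Friday's / Wednesday's / Tuesday's)
2. the amount of J, in percent of the Z charged of the flask you put first, at 8.0 d
3. the amount of J, in percent of the Z charged of the flask you put last, at 8.0 d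

Taking the logarithm of the Z fraction not yet J, with sign reversed, over the time, the last readings give 0.0648 d⁻¹ in the south-east run and 0.116 d⁻¹ in the south run. These carry the scatter of the readings. Between the two runs [X] rises from 0.052 M to 0.24 M, so the apparent order in X is 0.382. Saturday's and Wednesday's hold [Z] and [L] as in the runs, so a shift along [X] gives 51.0% for Saturday's and 37.4% for Wednesday's. At Friday's [X] the constant is 0.0971 d⁻¹. L was never varied, so Tuesday's is a guess: first order in L gives twice that constant and 78.8%.

The weak link is Friday's. The same constant gives 54.0%, which is 0.0810 M of J, more than the 0.0600 M of L charged. Assume one L per J. The one-to-one charge is then the zero of the scale, and Friday's L ceiling, the charged [L] over the charged [Z], is 40.0%. Saturday's and Wednesday's stand at 120%, above the whole of Z. With Z in excess, L is treated as pseudo-first-order, its constant being Friday's divided by the ceiling, and J climbs towards the ceiling to 34.3%. That is less than Wednesday's, and high if anything, since Z is held at its charge.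

The forecast, which differs from this reckoning in the last two places, ran Tuesday's > Saturday's > Friday's > Wednesday's, with 72% first and 35% last, and said of Friday's “Z exceeds L and X is drawn down”.

The flasks give Tuesday's > Saturday's > Wednesday's > Friday's, with 70.2% first and 29.2% last.

    Z + L → Q (k = 6.50 × 10⁻⁶ M⁻¹ s⁻¹)
    Z + X → E (k = 1.40 × 10⁻⁴ M⁻¹ s⁻¹)
    L + E → J (k = 5.00 × 10⁻⁵ M⁻¹ s⁻¹)
    2 X → D (k = 9.60 × 10⁻⁵ M⁻¹ s⁻¹)

The step L + E → J does take one L per J, and Friday's 29.2% lies 11 percentage points under its ceiling of 40.0%, with 33.7% at 80.0 d. Tuesday's ceiling of 240% stands above the whole of Z, yet its J ends at 70.2%: taking away the conversion 2 X → D lifts that J to 89.3%, so this conversion may be called the main reason for what is missing in Tuesday's. A flask like Tuesday's with [L] cut to 0.030 M has a ceiling of 60.0%, and at 8.00 d it holds J at 33.5% with 46.5% of the Z charged still standing as E.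

The data were computed on assumed constants; the scatter is artificial.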